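**Retrosynthetic overview**
1. Hanultarin is the mono-ferulate of (2R,3R)-(−)-secoisolariciresinol. The diol is C2-symmetric, so acylating either CH2OH gives the same compound; disconnect the ester C–O bond first.
2. Disconnect the central C8–C8' bond of the diol to two identical 3-arylpropanoyl units carrying an (S)-valinol-derived oxazolidinone; an oxidative enolate homocoupling sets both stereocentres (R,R) in one step.
3. All three phenols are carried as TBS ethers and removed together at the end with buffered fluoride, which spares the cinnamate C=C and the ester.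
4. No rings are formed: the three arenes are bought intact (dihydroferulic acid ×2, ferulic acid ×1), and the oxazolidinone ring is a recoverable auxiliary.

Assumption: dihydroferulic acid, ferulic acid and (S)-4-isopropyl-2-oxazolidinone are treated as commercial; secoisolariciresinol itself is deliberately not used, since that would be a semisynthesis.

**Route**

Step 1
Reactants: 1, 3-(4-hydroxy-3-methoxyphenyl)propanoic acid (dihydroferulic acid)
Product: 2, 3-[4-(tert-butyldimethylsilyloxy)-3-methoxyphenyl]propanoic acid
Conditions: TBSCl (2.5 eq), imidazole, DMF, rt; then AcOH/THF/H2O, rt (cleaves the silyl ester only)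
Reagents that add atoms: TBSCl, CC(C)(C)[Si](C)(C)Cl
Why: Silylation of phenol and acid followed by selective hydrolysis of the much more labile silyl ester leaves the aryl TBS ether.

Step 2
Reactants: 2, TBS-dihydroferulic acid; 3, (S)-4-isopropyloxazolidin-2-one
Product: 4, (S)-3-{3-[4-(TBSO)-3-methoxyphenyl]propanoyl}-4-isopropyloxazolidin-2-one
Conditions: PivCl, Et3N, THF, −20 → 0 °C; then 3, LiCl, rt
Reagents that add atoms: none (all product atoms come from 2 and 3)
Why: N-acylation of the Evans auxiliary through the mixed pivalic anhydride; the LiCl/Et3N variant avoids strong base, so the aryl silyl ether is untouched.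

Step 3
Reactants: 4 (2 molecules)
Product: 5, (2R,3R)-2,3-bis[4-(TBSO)-3-methoxybenzyl]-1,4-bis[(S)-4-isopropyl-2-oxooxazolidin-3-yl]butane-1,4-dione
Conditions: LDA (1.1 eq), THF, −78 °C; then anhydrous CuCl2 (1.2 eq), −78 °C → rt; NH4Cl quench; chromatography to remove minor diastereomers
Reagents that add atoms: none
Why: Oxidative homocoupling of the chelated Z-enolate. Each α-carbon forms the new C–C bond on the face opposite the isopropyl group, which with the (S)-auxiliary gives R at both centres (same facial sense as Evans alkylation). The minor R,S and S,S products are diastereomers and are separable.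

Step 4
Reactants: 5
Product: 6, (2R,3R)-2,3-bis[4-(TBSO)-3-methoxybenzyl]butane-1,4-diol (bis-TBS (−)-secoisolariciresinol); auxiliary 3 is recovered
Conditions: LiBH4 (excess), THF/MeOH, 0 °C → rt
Reagents that add atoms: none
Why: Reductive cleavage of both N-acyl oxazolidinones (through a lactone intermediate that is reduced further). The conditions are non-enolising, so the α-centres are not epimerised, and the aryl TBS ethers survive; the CIP descriptors stay R,R.

Step 5
Reactants: 7, (E)-ferulic acid
Product: 8, (E)-3-[4-(TBSO)-3-methoxyphenyl]acrylic acid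
Conditions: TBSCl (2.5 eq), imidazole, DMF, rt; then AcOH/THF/H2O, rt
Reagents that add atoms: TBSCl, CC(C)(C)[Si](C)(C)Cl
Why: Same bis-silylation and selective silyl-ester hydrolysis as step 1; the E-alkene is unaffected.

Step 6
Reactants: 6, bis-TBS diol (2.5 eq, excess recovered); 8, TBS-ferulic acid (1 eq)
Product: 9, (2R,3R)-4-hydroxy-2,3-bis[4-(TBSO)-3-methoxybenzyl]butyl (E)-3-[4-(TBSO)-3-methoxyphenyl]acrylate
Conditions: EDC·HCl, DMAP (cat.), CH2Cl2, 0 °C → rt, slow addition of 8; recycle unreacted 6
Reagents that add atoms: none
Why: Steglich esterification. The two primary OH groups are equivalent by C2 symmetry, so mono-acylation gives one product, and excess diol suppresses the diester. Mitsunobu is avoided because 1,4-diols cyclise to tetrahydrofurans.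

Step 7
Reactants: 9
Product: 10, hanultarin
Conditions: TBAF (3.5 eq)/AcOH (3.5 eq), THF, 0 °C
Reagents that add atoms: none
Why: Fluoride cleaves the three aryl silyl ethers rapidly, and the AcOH buffer protects the ester. Any 1,4-acyl shift is degenerate by C2 symmetry, and the stereocentres and E-alkene are untouched.

**Compound list**
1 | 3-(4-hydroxy-3-methoxyphenyl)propanoic acid | COc1cc(CCC(=O)O)ccc1O | starting material
2 | 3-[4-(TBSO)-3-methoxyphenyl]propanoic acid | COc1cc(CCC(=O)O)ccc1O[Si](C)(C)C(C)(C)C | intermediate
3 | (S)-4-isopropyloxazolidin-2-one | CC(C)[C@H]1COC(=O)N1 | starting material (recovered auxiliary)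
4 | (S)-3-{3-[4-(TBSO)-3-methoxyphenyl]propanoyl}-4-isopropyloxazolidin-2-one | CC(C)[C@H]1COC(=O)N1C(=O)CCc2ccc(O[Si](C)(C)C(C)(C)C)c(OC)c2 | intermediate
5 | (2R,3R)-bis-imide dimer | O=C(N1[C@@H](C(C)C)COC1=O)[C@H](Cc2ccc(O[Si](C)(C)C(C)(C)C)c(OC)c2)[C@@H](Cc2ccc(O[Si](C)(C)C(C)(C)C)c(OC)c2)C(=O)N1[C@@H](C(C)C)COC1=O | intermediate
6 | (2R,3R)-2,3-bis[4-(TBSO)-3-methoxybenzyl]butane-1,4-diol | OC[C@H](Cc1ccc(O[Si](C)(C)C(C)(C)C)c(OC)c1)[C@H](CO)Cc1ccc(O[Si](C)(C)C(C)(C)C)c(OC)c1 | intermediate
7 | (E)-ferulic acid | COc1cc(/C=C/C(=O)O)ccc1O | starting material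
8 | (E)-4-O-TBS-ferulic acid | COc1cc(/C=C/C(=O)O)ccc1O[Si](C)(C)C(C)(C)C | intermediate
9 | tris-TBS hanultarin | COc1cc(/C=C/C(=O)OC[C@H](Cc2ccc(O[Si](C)(C)C(C)(C)C)c(OC)c2)[C@H](CO)Cc2ccc(O[Si](C)(C)C(C)(C)C)c(OC)c2)ccc1O[Si](C)(C)C(C)(C)C | intermediate
10 | hanultarin | COc1cc(/C=C/C(=O)OC[C@H](Cc2ccc(O)c(OC)c2)[C@H](CO)Cc2ccc(O)c(OC)c2)ccc1O | target

**Step count**
Total: 7 steps. Longest linear sequence: 6 steps (1 → 2 → 4 → 5 → 6 → 9 → 10); step 5 is a one-step side branch.

**Three steps most likely to fail**
- **Step 3 (oxidative homocoupling):** yield and diastereoselectivity may be only moderate. Fallback: build the two centres stepwise from 4.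
  - Evans alkylation of 4 with tert-butyl bromoacetate (NaHMDS) sets the first R centre.
  - LiBH4 reduction and acid lactonisation give the (R)-β-arylmethyl-γ-butyrolactone.
  - trans-Selective alkylation of the lactone enolate with 4-(TBSO)-3-methoxybenzyl bromide gives bis-TBS (−)-matairesinol, which LiBH4 reduces to 6.
- **Step 6 (mono-acylation of a symmetric diol):** selectivity is statistical, so diester and recovered diol are unavoidable. Fallback: differentiate the two oxygens through the lactone.
  - Oxidise 6 with TEMPO/PhI(OAc)2 to the lactone (one product by symmetry), or intercept the lactone from the step 3 fallback.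
  - Open with hydroxide, O-silylate, and reduce the acid with BH3·SMe2 to the mono-TBS-protected diol.
  - Acylate the single free OH with 8, then desilylate globally.
- **Step 4 (reduction of a hindered bis-imide):** reduction may be sluggish, stop at the lactone, or open the oxazolidinone ring. Fallback: hydrolyse the auxiliaries with LiOH/H2O2 to the (R,R)-succinic acid, then reduce the diacid (or its anhydride) with BH3·THF to 6.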